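**Plan**

- Numbering used throughout (drimane numbering, for locants and CIP descriptors): ring A = C1–C2–C3–C4–C5–C10, ring B = C5–C6–C7–C8–C9–C10, C11 on C9.
- Enabling feature: ring B carries oxygen at C6, methyls at C8 and C10 and an oxidised C9, which is the carbon pattern of 2,6-dimethyl-1,4-benzoquinone. As its C6 monoketal, the C5=C10 edge is a dienophile onto which C1–C4 of ring A can be annulated.
- Retrosynthetic cuts, in order: C11–OAr, then C9–C11, then the second C4–CH3, then C1–C10 and C4–C5 together (Diels–Alder).
- Forward: ring B comes from the aromatic ring of phenol 1, ring A is closed by the [4+2], then the C4 methyl, C11 and the coumarin are attached.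
- Stereochemistry: C10 from the chiral catalyst; C5 by base equilibration to the trans-decalin; C3 by equatorial hydride attack; C9 by hydroboration anti to the C10 methyl.

Key step: step 3

Remark (assumption): the (S)-configured catalyst, (S)-3,3-diphenyl-1-(2-methylphenyl)tetrahydro-1H,3H-pyrrolo[1,2-c][1,3,2]oxazaborole activated with HNTf2, is taken to give (10R)-5. If the sense of induction is the opposite, its (R)-enantiomer is used in the same way.

**Route**

Step 1
Reactants: 1 4-methoxy-2,6-dimethylphenol
Product: 2 4,4-dimethoxy-2,6-dimethylcyclohexa-2,5-dien-1-one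
Conditions: PhI(OAc)2 (1.1 equiv), MeOH, 0 °C
Reagents that add atoms: methanol, CO
Why: Oxidative dearomatisation of a para-alkoxyphenol by the trivalent iodine reagent, with methanol capturing the ring carbon that already bears the methoxy group, is a standard entry to quinone monoketals and creates no stereocentre.

Step 2
Reactants: 3 pent-1-en-3-one
Product: 4 (Z)-3-(tert-butyldimethylsilyloxy)penta-1,3-diene
Conditions: TBSOTf (1.1 equiv), Et3N (1.3 equiv), Et2O, 0 °C
Reagents that add atoms: tert-butyldimethylsilyl trifluoromethanesulfonate, CC(C)(C)[Si](C)(C)OS(=O)(=O)C(F)(F)F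
Why: Soft enolisation (O-silylation by the silyl triflate, then deprotonation of the ethyl group by the amine) converts the vinyl ketone into the 2-silyloxydiene, and the Z enol ether, whose methyl is trans to the vinyl group and so points outward in the s-cis diene, is expected because it avoids A(1,3) strain between methyl and vinyl.

Step 3
Reactants: 2 4,4-dimethoxy-2,6-dimethylcyclohexa-2,5-dien-1-one; 4 (Z)-3-(tert-butyldimethylsilyloxy)penta-1,3-diene
Product: 5 (4R,5S,10R)-3-(tert-butyldimethylsilyloxy)-6,6-dimethoxy-4,8,10-trimethyl-cis-decalin-2,7-dien-9-one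
Conditions: (S)-3,3-diphenyl-1-(2-methylphenyl)tetrahydro-1H,3H-pyrrolo[1,2-c][1,3,2]oxazaborole·HNTf2 (20 mol %), CH2Cl2, −78 → −40 °C
Reagents that add atoms: none
Why: The protonated oxazaborolidine binds the C9 carbonyl, the only free carbonyl because C6 is masked as the ketal, and lowers the LUMO of the enone so that a concerted but asynchronous [4+2] cycloaddition takes place in which the enol-ether β-carbon of the diene (future C4) bonds to the enone β-carbon C5 ahead of the C1–C10 bond, leaving the silyloxy group para to the carbonyl-bearing C10. The closest known reaction type is the oxazaborolidinium-catalysed Diels–Alder reaction of quinone monoketals and 2-methylcycloalkenones with 2-silyloxydienes. Ring A is closed by intermolecular [4+2] cycloaddition, its six carbons coming from the four diene carbons and the C5=C10 edge of ring B. C10 is fixed by the catalyst, which must choose one of the two enantiotopic faces of either enone double bond; C5 follows from suprafacial addition and is therefore cis to the C10 methyl; C4 follows from the endo transition state (ring B under the diene) and the Z geometry of 4, which place the C4 methyl trans to H5, and this centre is of no consequence because C4 is later made quaternary. Besides enantioselectivity the step needs site and orientation control: only the two equivalent enone double bonds are dienophilic, and the orientation is dictated by the silyloxy group together with the single activating carbonyl.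

Step 4
Reactants: 5 (4R,5S,10R)-3-(tert-butyldimethylsilyloxy)-6,6-dimethoxy-4,8,10-trimethyl-cis-decalin-2,7-dien-9-one
Product: 6 (4R,5S,10R)-6,6-dimethoxy-4,8,10-trimethyl-cis-decalin-1,7-diene-3,9-dione
Conditions: Pd(OAc)2 (1.1 equiv), MeCN, 23 °C
Reagents that add atoms: none
Why: Saegusa–Ito oxidation: the enol silane transmetalates to a C2-bound palladium enolate whose only β-hydrogens are on C1, so β-hydride elimination gives the C1=C2 enone regiospecifically and leaves C4 as the only enolisable position next to the C3 carbonyl.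

Step 5
Reactants: 6 (4R,5S,10R)-6,6-dimethoxy-4,8,10-trimethyl-cis-decalin-1,7-diene-3,9-dione
Product: 8 (5S,10R)-6,6-dimethoxy-4,4,8,10-tetramethyl-cis-decalin-1,7-diene-3,9-dione, via lithium C3 dienolate 7 (not isolated)
Conditions: LiN(iPr)2 (1.15 equiv), THF, −78 °C; then MeI, DMPU, −78 → 0 °C
Reagents that add atoms: iodomethane, CI (LiN(iPr)2, CC(C)N([Li])C(C)C, supplies the lithium of intermediate 7 only)
Why: Kinetic α′-deprotonation and C-alkylation of an enone enolate: C2 is vinylic, C10 is quaternary and the C9 ketone has no α-hydrogen, so the base can only remove H4, and methylation of the cross-conjugated dienolate makes C4 the gem-dimethyl carbon and removes the C4 stereocentre, so that any exo adduct carried from step 3 converges.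

Step 6
Reactants: 8 (5S,10R)-6,6-dimethoxy-4,4,8,10-tetramethyl-cis-decalin-1,7-diene-3,9-dione
Product: 9 (5S,10R)-6,6-dimethoxy-4,4,8,10-tetramethyl-3-(triethylsilyloxy)-cis-decalin-2,7-dien-9-one
Conditions: Et3SiH (1.5 equiv), RhCl(PPh3)3 (2 mol %), benzene, 50 °C
Reagents that add atoms: triethylsilane, CC[SiH](CC)CC
Why: Rhodium-catalysed 1,4-hydrosilylation of an enone by a monohydrosilane places hydrogen on C1 and silicon on oxygen; the cis-disubstituted ring A enone should react in preference to the α-methylated ring B enone whose β-carbon is shielded by the ketal, much as the same catalyst hydrogenates only the disubstituted double bond of cross-conjugated 1,4-dien-3-ones, and the enol silane formed masks C3 for the next step.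

Step 7
Reactants: 9 (5S,10R)-6,6-dimethoxy-4,4,8,10-tetramethyl-3-(triethylsilyloxy)-cis-decalin-2,7-dien-9-one
Product: 10 (5R,10R)-6,6-dimethoxy-4,4,8,10-tetramethyl-9-methylidene-3-(triethylsilyloxy)-cis-decalin-2,7-diene
Conditions: Ph3PCH3Br (3 equiv), KN(SiMe3)2 (2.8 equiv), toluene, 0 → 23 °C; then 9, 80 °C
Reagents that add atoms: methyltriphenylphosphonium bromide, C[P+](c1ccccc1)(c1ccccc1)c1ccccc1.[Br-]
Why: Wittig methylenation: with C3 masked, C9 is the only carbonyl and it cannot be enolised, so an excess of salt-free ylide in hot toluene, the usual remedy for hindered ketones, should convert it into the exocyclic C9=C11 alkene without touching the ketal or the enol silane.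

Step 8
Reactants: 10 (5R,10R)-6,6-dimethoxy-4,4,8,10-tetramethyl-9-methylidene-3-(triethylsilyloxy)-cis-decalin-2,7-diene
Product: 12 (5S,10R)-4,4,8,10-tetramethyl-9-methylidene-trans-decal-7-ene-3,6-dione, via cis-fused diketone 11 (not isolated)
Conditions: 1 M HCl, THF, 23 °C; then DBU, toluene, 60 °C
Reagents that add atoms: water, O (supplies the C6 carbonyl oxygen)
Why: Aqueous acid hydrolyses the silyl enol ether and the dimethyl ketal, and the freed C6 ketone makes H5 acidic, so that the non-nucleophilic amidine base equilibrates C5 through the enolate to the trans-fused decalin, which is expected to be the more stable ring fusion in the 4,4,10-trimethyl series; C5 is thus set under thermodynamic control.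

Step 9
Reactants: 12 (5S,10R)-4,4,8,10-tetramethyl-9-methylidene-trans-decal-7-ene-3,6-dione
Product: 13 (3S,5S,10R)-3-hydroxy-4,4,8,10-tetramethyl-9-methylidene-trans-decal-7-en-6-one
Conditions: K[HB(sec-Bu)3] (1.1 equiv), THF, −78 °C; then H2O
Reagents that add atoms: none
Why: Reduction of a cyclohexanone by a bulky trialkylborohydride: in the rigid trans-decalin the hydride enters along the equatorial trajectory and gives the axial C3 alcohol, trans to the C10 methyl, as is usual for 4,4-dimethyl-3-oxo terpenoids, while the conjugated C6 carbonyl, flanked by C5 and the C4 methyls, should react more slowly.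

Step 10
Reactants: 13 (3S,5S,10R)-3-hydroxy-4,4,8,10-tetramethyl-9-methylidene-trans-decal-7-en-6-one
Product: 15 (3S,5S,6S,9R,10S)-9-(hydroxymethyl)-4,4,8,10-tetramethyl-trans-decal-7-ene-3,6-diol, via tris(9-BBN) adduct 14 (not isolated)
Conditions: 9-BBN (4 equiv), THF, 0 → 65 °C; then NaOH, H2O2, H2O, 0 → 23 °C
Reagents that add atoms: hydrogen peroxide, OO (oxygen on C11); 9-borabicyclo[3.3.1]nonane, B1C2CCCC1CCC2 (its boron stays only in intermediate 14)
Why: Hydroboration–oxidation: 9-BBN adds boron to the terminal C11 of the 1,1-disubstituted alkene and delivers hydrogen to C9 from the face opposite the axial C10 methyl, so that C11 ends up cis to that methyl (equatorial), it leaves the trisubstituted C7=C8 alone and reduces the C6 carbonyl in 1,2 fashion from the same open face to a temporary axial allylic alcohol, and alkaline peroxide then replaces boron by oxygen with retention.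

Step 11
Reactants: 15 (3S,5S,6S,9R,10S)-9-(hydroxymethyl)-4,4,8,10-tetramethyl-trans-decal-7-ene-3,6-diol; 16 umbelliferone
Product: 17 7-{[(3S,5S,6S,9R,10S)-3,6-dihydroxy-4,4,8,10-tetramethyl-trans-decal-7-en-9-yl]methoxy}-2H-chromen-2-one
Conditions: PPh3 (1.3 equiv), DIAD (1.3 equiv), THF, 0 → 23 °C
Reagents that add atoms: none
Why: Mitsunobu etherification: the phenol of umbelliferone (pKa near 8) displaces the alkoxyphosphonium of the primary C11 alcohol in an SN2 reaction while the two hindered secondary alcohols at C3 and C6 are not activated, and carrying C6 as the alcohol keeps H9 non-acidic so that no elimination toward the dienone can occur.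

Step 12
Reactants: 17 7-{[(3S,5S,6S,9R,10S)-3,6-dihydroxy-4,4,8,10-tetramethyl-trans-decal-7-en-9-yl]methoxy}-2H-chromen-2-one
Product: 18 ferocaulidin
Conditions: MnO2 (activated, excess), CH2Cl2, 23 °C
Reagents that add atoms: none
Why: MnO2 oxidises allylic alcohols selectively, so only the C6 carbinol is converted into the enone while the saturated C3 alcohol and the coumarin are untouched, and the neutral conditions avoid both vinylogous β-elimination of the aryloxy group and epimerisation at C9 or C5.

**Compound list**

1 | 4-methoxy-2,6-dimethylphenol | COc1cc(C)c(O)c(C)c1 | starting material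
2 | 4,4-dimethoxy-2,6-dimethylcyclohexa-2,5-dien-1-one | CC1=CC(OC)(OC)C=C(C)C1=O | intermediate
3 | pent-1-en-3-one | CCC(=O)C=C | starting material
4 | (Z)-3-(tert-butyldimethylsilyloxy)penta-1,3-diene | C=C/C(O[Si](C)(C)C(C)(C)C)=C/C | intermediate
5 | (4R,5S,10R)-3-(tert-butyldimethylsilyloxy)-6,6-dimethoxy-4,8,10-trimethyl-cis-decalin-2,7-dien-9-one (H5 cis to C10 methyl, C4 methyl trans to H5) | CC1=CC(OC)(OC)[C@H]2[C@@H](C)C(O[Si](C)(C)C(C)(C)C)=CC[C@@]2(C)C1=O | intermediate
6 | (4R,5S,10R)-6,6-dimethoxy-4,8,10-trimethyl-cis-decalin-1,7-diene-3,9-dione | CC1=CC(OC)(OC)[C@H]2[C@@H](C)C(=O)C=C[C@@]2(C)C1=O | intermediate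
7 | lithium dienolate of 6 (O–Li on C3, C3=C4 and C1=C2; C5 and C10 as in 6) | CC1=CC(OC)(OC)[C@H]2C(C)=C(O[Li])C=C[C@@]2(C)C1=O | intermediate
8 | (5S,10R)-6,6-dimethoxy-4,4,8,10-tetramethyl-cis-decalin-1,7-diene-3,9-dione | CC1=CC(OC)(OC)[C@H]2C(C)(C)C(=O)C=C[C@@]2(C)C1=O | intermediate
9 | (5S,10R)-6,6-dimethoxy-4,4,8,10-tetramethyl-3-(triethylsilyloxy)-cis-decalin-2,7-dien-9-one | CC1=CC(OC)(OC)[C@H]2C(C)(C)C(O[Si](CC)(CC)CC)=CC[C@@]2(C)C1=O | intermediate
10 | (5R,10R)-6,6-dimethoxy-4,4,8,10-tetramethyl-9-methylidene-3-(triethylsilyloxy)-cis-decalin-2,7-diene | CC1=CC(OC)(OC)[C@H]2C(C)(C)C(O[Si](CC)(CC)CC)=CC[C@@]2(C)C1=C | intermediate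
11 | (5R,10R)-4,4,8,10-tetramethyl-9-methylidene-cis-decal-7-ene-3,6-dione | CC1=CC(=O)[C@H]2C(C)(C)C(=O)CC[C@@]2(C)C1=C | intermediate
12 | (5S,10R)-4,4,8,10-tetramethyl-9-methylidene-trans-decal-7-ene-3,6-dione | CC1=CC(=O)[C@@H]2C(C)(C)C(=O)CC[C@@]2(C)C1=C | intermediate
13 | (3S,5S,10R)-3-hydroxy-4,4,8,10-tetramethyl-9-methylidene-trans-decal-7-en-6-one (axial 3-OH, trans to C10 methyl) | CC1=CC(=O)[C@@H]2C(C)(C)[C@@H](O)CC[C@@]2(C)C1=C | intermediate
14 | tris(9-borabicyclo[3.3.1]nonan-9-yl) adduct: B on C11, O–B on C3 and C6, stereocentres as in 15 | CC1=C[C@H](OB3C4CCCC3CCC4)[C@@H]2C(C)(C)[C@@H](OB3C4CCCC3CCC4)CC[C@@]2(C)[C@@H]1CB3C4CCCC3CCC4 | intermediate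
15 | (3S,5S,6S,9R,10S)-9-(hydroxymethyl)-4,4,8,10-tetramethyl-trans-decal-7-ene-3,6-diol (C11 and 6-OH cis to C10 methyl, 3-OH trans to it) | CC1=C[C@H](O)[C@@H]2C(C)(C)[C@@H](O)CC[C@@]2(C)[C@@H]1CO | intermediate
16 | umbelliferone (7-hydroxy-2H-chromen-2-one) | O=c1ccc2ccc(O)cc2o1 | starting material
17 | 7-{[(3S,5S,6S,9R,10S)-3,6-dihydroxy-4,4,8,10-tetramethyl-trans-decal-7-en-9-yl]methoxy}-2H-chromen-2-one | CC1=C[C@H](O)[C@@H]2C(C)(C)[C@@H](O)CC[C@@]2(C)[C@@H]1COc1ccc2ccc(=O)oc2c1 | intermediate
18 | ferocaulidin, 7-{[(3S,5S,9R,10S)-3-hydroxy-4,4,8,10-tetramethyl-6-oxo-trans-decal-7-en-9-yl]methoxy}-2H-chromen-2-one | CC1=CC(=O)[C@@H]2C(C)(C)[C@@H](O)CC[C@@]2(C)[C@@H]1COc1ccc2ccc(=O)oc2c1 | target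

**Count and risks**

Total step count: 12. Longest linear sequence: 11 steps (step 1 or step 2, then steps 3 to 12).

Three steps most likely to fail:

1. Step 3. The cycloaddition may be slow at the α-methylated, ketal-flanked enone, and enantiofacial discrimination may be weak because the C9 carbonyl sits between two vinylic methyls and binds the bulky boron cation poorly; the acidic catalyst may also protodesilylate the diene. Fallback: setting out from 2 and 4, the cycloaddition is run without asymmetric induction, promoted by an achiral Lewis acid such as Me2AlCl in CH2Cl2 at low temperature (or thermally under high pressure). This should give the same endo, cis-fused adduct as the racemate, that is 5 together with its mirror image, the (4S,5R,10S)-adduct F1. The enantiomers are then separated by preparative chromatography on a chiral stationary phase, and the route is rejoined at 5.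

2. Step 9. Hydride may be delivered to the dienone instead of the C3 ketone, by 1,6-addition at the exocyclic C11 methylene or 1,2-addition at C6, so that chemoselectivity is lost. Fallback: setting out from 12, a Luche reduction (NaBH4, CeCl3·7H2O, MeOH, −78 °C) should reduce only the conjugated C6 carbonyl, from the face opposite the axial methyls, to (5S,6S,10R)-6-hydroxy-4,4,8,10-tetramethyl-9-methylidene-trans-decal-7-en-3-one F2. With the dienone removed, excess K[HB(sec-Bu)3] in THF at −78 °C reduces C3 from the equatorial side to (3S,5S,6S,10R)-4,4,8,10-tetramethyl-9-methylidene-trans-decal-7-ene-3,6-diol F3. Hydroboration of F3 with 9-BBN then gives the tris(boryl) adduct 14, where the route is rejoined before the oxidative work-up to 15.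

3. Step 6. The rhodium hydride addition may not discriminate sufficiently between the two enones, or 1,2-hydrosilylation may compete. Fallback: setting out from 8, the cis-disubstituted C1=C2 bond is hydrogenated with H2 and RhCl(PPh3)3 in benzene, conditions under which the trisubstituted C7=C8 bond is not reduced, to give (5S,10R)-6,6-dimethoxy-4,4,8,10-tetramethyl-cis-decal-7-ene-3,9-dione F4. Because C4 is quaternary and C9 has no α-hydrogen, LiN(iPr)2 in THF at −78 °C can only form the C2=C3 lithium enolate of F4 F5, and trapping with Et3SiCl gives 9, where the route is rejoined.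

**Further compounds**

F1 | step 3 | (4S,5R,10S)-3-(tert-butyldimethylsilyloxy)-6,6-dimethoxy-4,8,10-trimethyl-cis-decalin-2,7-dien-9-one (enantiomer of 5) | CC1=CC(OC)(OC)[C@@H]2[C@H](C)C(O[Si](C)(C)C(C)(C)C)=CC[C@]2(C)C1=O
F2 | step 9 | (5S,6S,10R)-6-hydroxy-4,4,8,10-tetramethyl-9-methylidene-trans-decal-7-en-3-one | CC1=C[C@H](O)[C@@H]2C(C)(C)C(=O)CC[C@@]2(C)C1=C
F3 | step 9 | (3S,5S,6S,10R)-4,4,8,10-tetramethyl-9-methylidene-trans-decal-7-ene-3,6-diol | CC1=C[C@H](O)[C@@H]2C(C)(C)[C@@H](O)CC[C@@]2(C)C1=C
F4 | step 6 | (5S,10R)-6,6-dimethoxy-4,4,8,10-tetramethyl-cis-decal-7-ene-3,9-dione | CC1=CC(OC)(OC)[C@H]2C(C)(C)C(=O)CC[C@@]2(C)C1=O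
F5 | step 6 | C2=C3 lithium enolate of F4 | CC1=CC(OC)(OC)[C@H]2C(C)(C)C(O[Li])=CC[C@@]2(C)C1=O
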